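The route rests on opening ring C at C2–C3: the flavanone is unfolded to an achiral aryl benzyl ether in which ring A carries a diazoacetyl group (future C4 and C3) and the future O1 carries the ring B benzyl group (future C2). C2, the only stereocentre, is both α to O1 and benzylic to the electron-rich ring B, so its C–H bonds are ideal partners for a metal carbenoid. A chiral dirhodium catalyst lets the C3 carbenoid insert into one of the two enantiotopic C2–H bonds, which in one operation closes the pyranone ring, forms C2–C3 and sets the (2S) centre. Geranyl, MOM and silyl groups are already in place.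

Key step: step 8

Assumption: the sense of induction of the prolinate catalyst on this substrate cannot be predicted with confidence; the ligand enantiomer favouring the (2S)-product is chosen in a trial run.

Numbering note: late compounds use flavanone numbering (O1, C2, C3, C4, C4a, C5–C8, C8a; ring B primed); "geranyl" means (2E)-3,7-dimethylocta-2,6-dien-1-yl.

Step 1
Reactants: 1 2',4',6'-trihydroxyacetophenone; 2 geranyl bromide
Product: 3 1-[3-geranyl-2,4,6-trihydroxyphenyl]ethan-1-one
Conditions: DBU (1.1 equiv), THF, 0 °C to rt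
Reagents that add atoms: none
Why: C-alkylation of the ambident phloroglucinol-type anion (SN2 allylation of a vinylogous enolate) at either of the two equivalent free ring carbons should give a single mono-C-geranyl regioisomer, and direct displacement at the primary allylic bromide keeps the (E)-olefin.

Step 2
Reactants: 3 1-[3-geranyl-2,4,6-trihydroxyphenyl]ethan-1-one
Product: 4 1-[3-geranyl-2,6-dihydroxy-4-(methoxymethoxy)phenyl]ethan-1-one
Conditions: MOMCl (1.05 equiv), iPr2NEt, CH2Cl2, −10 to 0 °C
Reagents that add atoms: chloromethyl methyl ether (MOMCl), COCCl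
Why: Williamson-type etherification in which the 4-hydroxyl, para to the acetyl group and the only one not locked in a hydrogen bond to the carbonyl, is the most acidic and most exposed oxygen, so one equivalent of MOMCl should cap it first.

Step 3
Reactants: 5 3-hydroxy-4,5-dimethoxybenzaldehyde
Product: 6 3,4-dimethoxy-5-(methoxymethoxy)benzaldehyde
Conditions: MOMCl, iPr2NEt, CH2Cl2, 0 °C to rt
Reagents that add atoms: chloromethyl methyl ether (MOMCl), COCCl
Why: Williamson-type etherification of the only phenol, which masks the future 3'-hydroxyl for the basic and carbenoid steps ahead.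

Step 4
Reactants: 6 3,4-dimethoxy-5-(methoxymethoxy)benzaldehyde
Product: 7 [3,4-dimethoxy-5-(methoxymethoxy)phenyl]methanol
Conditions: NaBH4, MeOH, 0 °C
Reagents that add atoms: none
Why: Borohydride reduction of the aryl aldehyde to the primary benzylic alcohol, to which the MOM ether is inert.

Step 5
Reactants: 4 1-[3-geranyl-2,6-dihydroxy-4-(methoxymethoxy)phenyl]ethan-1-one; 7 [3,4-dimethoxy-5-(methoxymethoxy)phenyl]methanol
Product: 8 1-[6-{[3,4-dimethoxy-5-(methoxymethoxy)phenyl]methoxy}-3-geranyl-2-hydroxy-4-(methoxymethoxy)phenyl]ethan-1-one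
Conditions: PPh3, DIAD, THF, 0 °C to rt
Reagents that add atoms: none
Why: Mitsunobu etherification of a primary benzylic alcohol under neutral conditions, in which the chelated phenol flanked only by a ring hydrogen should react in preference to the one wedged between acetyl and geranyl, while the remaining hydroxyl is then held by the carbonyl so that a second alkylation is slow.

Step 6
Reactants: 8 1-[6-{[3,4-dimethoxy-5-(methoxymethoxy)phenyl]methoxy}-3-geranyl-2-hydroxy-4-(methoxymethoxy)phenyl]ethan-1-one
Product: 9 1-[2-(tert-butyldimethylsilyloxy)-6-{[3,4-dimethoxy-5-(methoxymethoxy)phenyl]methoxy}-3-geranyl-4-(methoxymethoxy)phenyl]ethan-1-one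
Conditions: TBSCl, imidazole, DMAP (cat.), DMF, 40 °C
Reagents that add atoms: tert-butyldimethylsilyl chloride (TBSCl), CC(C)(C)[Si](C)(C)Cl
Why: Silylation of the last, hindered and chelated phenol under imidazole/DMAP activation, a silyl ether being chosen for the future O5 because its oxygen is weakly basic and it offers no C–H bond α to oxygen to the carbenoid of step 8.

Step 7
Reactants: 9 1-[2-(tert-butyldimethylsilyloxy)-6-{[3,4-dimethoxy-5-(methoxymethoxy)phenyl]methoxy}-3-geranyl-4-(methoxymethoxy)phenyl]ethan-1-one
Product: 11 2-diazo-1-[2-(tert-butyldimethylsilyloxy)-6-{[3,4-dimethoxy-5-(methoxymethoxy)phenyl]methoxy}-3-geranyl-4-(methoxymethoxy)phenyl]ethan-1-one, via trifluoroacetyl diketone 10 (not isolated)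
Conditions: LiN(SiMe3)2, THF, −78 °C; CF3CO2CH2CF3, −78 °C; cold dil. HCl work-up; then MsN3, Et3N, H2O (1 equiv), MeCN, rt
Reagents that add atoms: methanesulfonyl azide, CS(=O)(=O)N=[N+]=[N-]; 2,2,2-trifluoroethyl trifluoroacetate, O=C(OCC(F)(F)F)C(F)(F)F (its trifluoroacetyl group stays in intermediate 10 only)
Why: Detrifluoroacetylative (deacylative Regitz-type) diazo transfer, in which kinetic enolate formation at the methyl group and Claisen-type trifluoroacetylation at −78 °C (cold enough to outrun silyl migration) activate the α-carbon and the sulfonyl azide then delivers N2 with loss of the trifluoroacetyl group as the sulfonamide.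

Step 8
Reactants: 11 2-diazo-1-[2-(tert-butyldimethylsilyloxy)-6-{[3,4-dimethoxy-5-(methoxymethoxy)phenyl]methoxy}-3-geranyl-4-(methoxymethoxy)phenyl]ethan-1-one
Product: 12 (2S)-5-(tert-butyldimethylsilyloxy)-2-[3,4-dimethoxy-5-(methoxymethoxy)phenyl]-6-geranyl-7-(methoxymethoxy)-2,3-dihydro-4H-chromen-4-one
Conditions: Rh2(BSP)4 [dirhodium tetrakis(N-benzenesulfonylprolinate)] (2 mol %, the enantiomer that gives 12), CH2Cl2, slow addition of 11, 0 °C to rt
Reagents that add atoms: none
Why: The dirhodium catalyst expels N2 from 11 to give an electrophilic rhodium carbenoid at C3, which inserts through a concerted, hydride-transfer-like three-centre transition state into one C–H bond of the O–CH2–aryl group, forming the C2–C3 bond and turning the carbenoid carbon into the C3 methylene. The closest known reaction type is the enantioselective intramolecular C–H insertion of 2-alkoxyaryl diazomethyl ketones to 2-substituted chroman-4-ones under chiral divalent rhodium carboxylates. Ring C closes as a six-membered ring by 1,6-insertion, the only C–H mode open to the carbenoid because the 1,5-position is the ether oxygen itself. The new stereocentre C2 arises from the choice between the two enantiotopic benzylic hydrogens, which is dictated by the chiral prolinate ligands around the rhodium–rhodium core. The step needs C–H insertion to beat oxonium ylide formation at O1 (followed by a benzyl shift) and any reaction at the other ortho oxygen; this is secured by the carboxylate-ligated rhodium catalyst in a non-coordinating solvent, by the doubly activated C–H bond (α to oxygen and benzylic to ring B with its para methoxy group) and by the silyl ether at O5, whose oxygen is non-basic and which has no C–H bond α to oxygen. The geranyl double bonds and the two MOM groups sit meta or further from the carbenoid and cannot reach it within one molecule, and slow addition keeps bimolecular pathways down.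

Step 9
Reactants: 12 (2S)-5-(tert-butyldimethylsilyloxy)-2-[3,4-dimethoxy-5-(methoxymethoxy)phenyl]-6-geranyl-7-(methoxymethoxy)-2,3-dihydro-4H-chromen-4-one
Product: 13 (2S)-6-geranyl-5,7-dihydroxy-2-(3-hydroxy-4,5-dimethoxyphenyl)-2,3-dihydro-4H-chromen-4-one
Conditions: 3 M aq. HCl, MeOH, 40 °C
Reagents that add atoms: none
Why: Acid-catalysed methanolysis (acetal and silyl ether solvolysis) should remove both MOM groups and the phenolic silyl ether at O5 in one operation, flavanones being configurationally stable to acid so that C2 is untouched, while the moderate temperature spares the geranyl olefins.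

Compound list
1 | 2',4',6'-trihydroxyacetophenone | CC(=O)c1c(O)cc(O)cc1O | starting material
2 | geranyl bromide, (2E)-1-bromo-3,7-dimethylocta-2,6-diene | BrC/C=C(\C)CCC=C(C)C | starting material
3 | 1-[3-geranyl-2,4,6-trihydroxyphenyl]ethan-1-one | CC(=O)c1c(O)cc(O)c(C/C=C(\C)CCC=C(C)C)c1O | intermediate
4 | 1-[3-geranyl-2,6-dihydroxy-4-(methoxymethoxy)phenyl]ethan-1-one | CC(=O)c1c(O)cc(OCOC)c(C/C=C(\C)CCC=C(C)C)c1O | intermediate
5 | 3-hydroxy-4,5-dimethoxybenzaldehyde | COc1cc(C=O)cc(O)c1OC | starting material
6 | 3,4-dimethoxy-5-(methoxymethoxy)benzaldehyde | COc1cc(C=O)cc(OCOC)c1OC | intermediate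
7 | [3,4-dimethoxy-5-(methoxymethoxy)phenyl]methanol | COc1cc(CO)cc(OCOC)c1OC | intermediate
8 | 1-[6-{[3,4-dimethoxy-5-(methoxymethoxy)phenyl]methoxy}-3-geranyl-2-hydroxy-4-(methoxymethoxy)phenyl]ethan-1-one | CC(=O)c1c(OCc2cc(OC)c(OC)c(OCOC)c2)cc(OCOC)c(C/C=C(\C)CCC=C(C)C)c1O | intermediate
9 | 1-[2-(tert-butyldimethylsilyloxy)-6-{[3,4-dimethoxy-5-(methoxymethoxy)phenyl]methoxy}-3-geranyl-4-(methoxymethoxy)phenyl]ethan-1-one | CC(=O)c1c(OCc2cc(OC)c(OC)c(OCOC)c2)cc(OCOC)c(C/C=C(\C)CCC=C(C)C)c1O[Si](C)(C)C(C)(C)C | intermediate
10 | 1-[2-(tert-butyldimethylsilyloxy)-6-{[3,4-dimethoxy-5-(methoxymethoxy)phenyl]methoxy}-3-geranyl-4-(methoxymethoxy)phenyl]-4,4,4-trifluorobutane-1,3-dione (not isolated) | O=C(CC(=O)C(F)(F)F)c1c(OCc2cc(OC)c(OC)c(OCOC)c2)cc(OCOC)c(C/C=C(\C)CCC=C(C)C)c1O[Si](C)(C)C(C)(C)C | intermediate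
11 | 2-diazo-1-[2-(tert-butyldimethylsilyloxy)-6-{[3,4-dimethoxy-5-(methoxymethoxy)phenyl]methoxy}-3-geranyl-4-(methoxymethoxy)phenyl]ethan-1-one | [N-]=[N+]=CC(=O)c1c(OCc2cc(OC)c(OC)c(OCOC)c2)cc(OCOC)c(C/C=C(\C)CCC=C(C)C)c1O[Si](C)(C)C(C)(C)C | intermediate
12 | (2S)-5-(tert-butyldimethylsilyloxy)-2-[3,4-dimethoxy-5-(methoxymethoxy)phenyl]-6-geranyl-7-(methoxymethoxy)-2,3-dihydro-4H-chromen-4-one | COc1cc([C@@H]2CC(=O)c3c(cc(OCOC)c(C/C=C(\C)CCC=C(C)C)c3O[Si](C)(C)C(C)(C)C)O2)cc(OCOC)c1OC | intermediate
13 | (2S)-6-geranyl-5,7-dihydroxy-2-(3-hydroxy-4,5-dimethoxyphenyl)-2,3-dihydro-4H-chromen-4-one (CNP0228243.1) | COc1cc([C@@H]2CC(=O)c3c(cc(O)c(C/C=C(\C)CCC=C(C)C)c3O)O2)cc(O)c1OC | target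

Total step count: 9. Longest linear sequence: 7 steps (steps 1, 2, 5, 6, 7, 8 and 9, from 1); steps 3 and 4 build the ring B alcohol in parallel.

Steps most likely to fail

Step 8 (key step). The carbenoid may be captured by the lone pair of O1 to give a five-membered oxonium ylide that rearranges by a 1,2-benzyl shift, or the catalyst may discriminate poorly between the two enantiotopic benzylic hydrogens. The fallback closes ring C at O1–C2 by classical chemistry; it sets out from 4 and 6 and comes back to the route at 13. Claisen–Schmidt condensation of 4 with 6 (KOH, EtOH/H2O, rt) should give the (E)-chalcone F1. Oxa-Michael ring closure (NaOAc, EtOH, reflux) should then give the racemic 6-geranyl flavanone F2 together with the 8-geranyl isomer F3, which arises by closure through the hindered hydroxyl and is removed by chromatography. Kinetic resolution of F2 by asymmetric transfer hydrogenation (RhCl(C5Me5)[(R,R)-TsDPEN] or its mirror image, HCO2H/Et3N, EtOAc, rt; the catalyst antipode that consumes the (2R)-enantiomer is chosen in a trial run) should reduce the unwanted antipode to the cis-flavan-4-ol F5 and leave the (2S)-flavanone F4. The chelated ketone may need a longer reaction time here. F4 is then deprotected under the conditions of step 9 to give 13.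

Step 2. One equivalent of MOMCl may over-alkylate to the bis-ether or partly alkylate a chelated hydroxyl, giving mixtures that are hard to separate. The fallback replaces kinetic mono-protection by over-protection followed by chelation-directed unmasking; it sets out from 3 and comes back at 4. Exhaustive etherification of the two reactive hydroxyls (MOMCl, 2.5 equiv, iPr2NEt, CH2Cl2, rt) should give the bis-MOM ether F6, the buried 2-hydroxyl staying free. MgBr2·OEt2 (Et2O/toluene, rt) then binds between the carbonyl oxygen and the MOM oxygen peri to it and should cleave only that acetal, returning 4.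

Step 9. Protonation of the geranyl double bonds in methanolic HCl may lead to cyclisation onto the freshly liberated flanking phenols or to addition of methanol before all three protecting groups have gone. The fallback unmasks in two non-protic stages; it sets out from 12 and comes back at 13. Brief Lewis acid–thiol transacetalisation (ZnBr2, n-PrSH, CH2Cl2, 0 °C, minutes) should remove both MOM groups and give the silyl ether diphenol F7. Fluoride desilylation (Et3N·3HF, THF, rt), which is non-basic and so should not open the flavanone, then gives 13.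

Further compounds
F1 | step 8 | (2E)-1-[3-geranyl-2,6-dihydroxy-4-(methoxymethoxy)phenyl]-3-[3,4-dimethoxy-5-(methoxymethoxy)phenyl]prop-2-en-1-one | O=C(/C=C/c1cc(OC)c(OC)c(OCOC)c1)c1c(O)cc(OCOC)c(C/C=C(\C)CCC=C(C)C)c1O
F2 | step 8 | racemic 2-[3,4-dimethoxy-5-(methoxymethoxy)phenyl]-6-geranyl-5-hydroxy-7-(methoxymethoxy)-2,3-dihydro-4H-chromen-4-one | COc1cc(C2CC(=O)c3c(cc(OCOC)c(C/C=C(\C)CCC=C(C)C)c3O)O2)cc(OCOC)c1OC
F3 | step 8 | racemic 2-[3,4-dimethoxy-5-(methoxymethoxy)phenyl]-8-geranyl-5-hydroxy-7-(methoxymethoxy)-2,3-dihydro-4H-chromen-4-one | COc1cc(C2CC(=O)c3c(O)cc(OCOC)c(C/C=C(\C)CCC=C(C)C)c3O2)cc(OCOC)c1OC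
F4 | step 8 | (2S)-2-[3,4-dimethoxy-5-(methoxymethoxy)phenyl]-6-geranyl-5-hydroxy-7-(methoxymethoxy)-2,3-dihydro-4H-chromen-4-one | COc1cc([C@@H]2CC(=O)c3c(cc(OCOC)c(C/C=C(\C)CCC=C(C)C)c3O)O2)cc(OCOC)c1OC
F5 | step 8 | (2R,4R)-2-[3,4-dimethoxy-5-(methoxymethoxy)phenyl]-6-geranyl-7-(methoxymethoxy)-3,4-dihydro-2H-chromene-4,5-diol | COc1cc([C@H]2C[C@@H](O)c3c(cc(OCOC)c(C/C=C(\C)CCC=C(C)C)c3O)O2)cc(OCOC)c1OC
F6 | step 2 | 1-[3-geranyl-2-hydroxy-4,6-bis(methoxymethoxy)phenyl]ethan-1-one | CC(=O)c1c(OCOC)cc(OCOC)c(C/C=C(\C)CCC=C(C)C)c1O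
F7 | step 9 | (2S)-5-(tert-butyldimethylsilyloxy)-6-geranyl-7-hydroxy-2-(3-hydroxy-4,5-dimethoxyphenyl)-2,3-dihydro-4H-chromen-4-one | COc1cc([C@@H]2CC(=O)c3c(cc(O)c(C/C=C(\C)CCC=C(C)C)c3O[Si](C)(C)C(C)(C)C)O2)cc(O)c1OC
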